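**Retrosynthetic overview**
- The target is cut back to its 3,4‑bis(acetoxymethyl) diacetate; the acetates keep the primary OH groups from competing in the ring closure.
- Key disconnection: both C–O bonds of the oxolane. They come from a formal oxygen insertion into the bis‑benzylic C–C bond of a 1,2‑bis(4‑hydroxyaryl)cyclobutane, via a meso bis‑quinone methide that takes up one water.
- The cyclobutane comes from a [2+2] photoadduct of the syringyl stilbene with one molecule of maleic anhydride; its cis ring fusion becomes the cis C3/C4 pair of the target.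
- The stilbene comes from McMurry coupling of syringaldehyde.
- Ring order: the temporary cyclobutane first, the oxolane (the only ring of the target besides the arenes) last, by C–O bond formation.

Assumption: the SMILES encodes the meso (2R,3S,4R,5S) isomer (2,3‑trans, 3,4‑cis, 4,5‑trans; mirror plane through O and the C3–C4 midpoint), so the target is achiral, only relative configuration has to be controlled, and chiral intermediates are racemic.

**Step 1**
Reactants: 1 syringaldehyde (4‑hydroxy‑3,5‑dimethoxybenzaldehyde), 2 equiv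
Product: 2 (E)‑4,4'‑(ethene‑1,2‑diyl)bis(2,6‑dimethoxyphenol)
Conditions: TiCl4 (3 equiv), Zn dust (6 equiv), THF, 0 °C then reflux
Reagents that add atoms: none
Why: McMurry reductive carbonyl homocoupling (pinacol coupling on low‑valent titanium, then deoxygenation) gives the thermodynamically favoured E‑stilbene, the free phenols being carried as titanium phenoxides by the extra reagent.

**Step 2**
Reactants: 2 (E)‑4,4'‑(ethene‑1,2‑diyl)bis(2,6‑dimethoxyphenol); 3 maleic anhydride
Product: 4 rac‑6,7‑bis(4‑hydroxy‑3,5‑dimethoxyphenyl)‑3‑oxabicyclo[3.2.0]heptane‑2,4‑dione (cis ring fusion; aryl groups trans to each other)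
Conditions: 365 nm LEDs, degassed EtOAc, stilbene 0.02 M, anhydride 0.1 M, 20 °C
Reagents that add atoms: none
Why: [2+2] photocycloaddition through the stilbene–maleic anhydride exciplex/charge‑transfer complex (known for trans‑stilbene) joins one anhydride to one stilbene with nothing lost; the five‑membered anhydride can only be cis‑fused, which sets the cis relationship of the two future CH2OH carbons, and any scrambling at the aryl carbons is harmless because those centres are erased in step 5.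

**Step 3**
Reactants: 4 rac‑6,7‑bis(4‑hydroxy‑3,5‑dimethoxyphenyl)‑3‑oxabicyclo[3.2.0]heptane‑2,4‑dione
Product: 5 rac‑[3,4‑bis(4‑hydroxy‑3,5‑dimethoxyphenyl)cyclobutane‑1,2‑diyl]dimethanol (1,2‑cis; 3,4‑trans)
Conditions: LiAlH4 (4 equiv), THF, −10 → 20 °C (4 added to the hydride); aq. KNaC4H4O6 work‑up
Reagents that add atoms: none
Why: Hydride reduction of a cyclic anhydride to the 1,4‑diol touches no stereocentre, and inverse addition makes carbonyl reduction outrun any phenoxide‑driven opening of the cyclobutane.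

**Step 4**
Reactants: 5 rac‑[3,4‑bis(4‑hydroxy‑3,5‑dimethoxyphenyl)cyclobutane‑1,2‑diyl]dimethanol
Product: 6 rac‑[3,4‑bis(4‑hydroxy‑3,5‑dimethoxyphenyl)cyclobutane‑1,2‑diyl]bis(methylene) diacetate (1,2‑cis; 3,4‑trans)
Conditions: Novozym 435 (immobilised Candida antarctica lipase B), vinyl acetate (6 equiv), THF, 40 °C
Reagents that add atoms: vinyl acetate, C=COC(C)=O
Why: Lipase‑catalysed transesterification acylates primary aliphatic OH chemoselectively and leaves the hindered 2,6‑dimethoxyphenols free, as step 5 requires; no stereocentre is affected.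

**Step 5**
Reactants: 6 rac‑[3,4‑bis(4‑hydroxy‑3,5‑dimethoxyphenyl)cyclobutane‑1,2‑diyl]bis(methylene) diacetate
Product: 10 [(2R,3S,4R,5S)‑2,5‑bis(4‑hydroxy‑3,5‑dimethoxyphenyl)oxolane‑3,4‑diyl]bis(methylene) diacetate, via bis‑quinone methide 7 (not isolated), via hydroxy quinone methide 8 (not isolated), via epimer mixture 9 (not isolated)
Conditions: Ag2O (3 equiv), 4 Å MS, CH2Cl2, N2, dark, 20 °C; filter; acetone/NaOAc–AcOH buffer pH 5 (4:1), 20 °C; extract, dry; then BF3·OEt2 (0.3 equiv), CH2Cl2, −30 → 0 °C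
Reagents that add atoms: water, O
Why: Proposed new method: an oxidative oxygen insertion into the strained bis‑benzylic C–C σ‑bond of a 1,2‑bis(4‑hydroxyaryl)cyclobutane, in which Ag2O makes the hindered phenoxyl radical, β‑scission of the C3–C4 ring bond (a cyclobutylcarbinyl‑type opening, estimated exothermic by more than 10 kcal/mol because about 26 kcal/mol of strain is released) and loss of the second phenolic hydrogen give the closed‑shell meso bis‑quinone methide 7 with the two CH2OAc‑bearing carbons untouched, water then adds 1,6 to one quinone methide (8) and the new benzylic OH closes 5‑exo onto the other to form both C–O bonds of the oxolane (9), and catalytic BF3·OEt2 reversibly re‑ionises the 4‑hydroxybenzylic C–O bonds so that C2 and C5 settle in the thermodynamic arrangement with each aryl trans to its neighbouring CH2OAc (10); the closest known reaction types are the water trapping of 8–8‑coupled bis‑quinone methides from γ‑acylated sinapyl alcohol to 2,5‑diaryl‑3,4‑bis(acyloxymethyl)oxolanes, nucleophile‑triggered ring opening of arylcyclopropane radical cations, and BF3·OEt2 epimerisation of 2‑aryl‑oxolane lignans to the 2,3‑trans isomers.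

**Step 6**
Reactants: 10 [(2R,3S,4R,5S)‑2,5‑bis(4‑hydroxy‑3,5‑dimethoxyphenyl)oxolane‑3,4‑diyl]bis(methylene) diacetate
Product: 11 [(2R,3S,4R,5S)‑2,5‑bis(4‑hydroxy‑3,5‑dimethoxyphenyl)oxolane‑3,4‑diyl]dimethanol (target)
Conditions: K2CO3 (0.3 equiv), MeOH, N2, 0 → 20 °C; Amberlite IR‑120 (H+ form) quench
Reagents that add atoms: none
Why: Zemplén‑type transesterification removes both acetates under mild base at room temperature, where the benzylic ethers do not open, so no stereocentre is disturbed.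

**Compound list**
1 | syringaldehyde (4‑hydroxy‑3,5‑dimethoxybenzaldehyde) | COc1cc(C=O)cc(OC)c1O | starting material
2 | (E)‑4,4'‑(ethene‑1,2‑diyl)bis(2,6‑dimethoxyphenol) | COc1cc(/C=C/c2cc(OC)c(O)c(OC)c2)cc(OC)c1O | intermediate
3 | maleic anhydride | O=C1OC(=O)C=C1 | starting material
4 | rac‑6,7‑bis(4‑hydroxy‑3,5‑dimethoxyphenyl)‑3‑oxabicyclo[3.2.0]heptane‑2,4‑dione, cis‑fused, aryls trans | O=C1OC(=O)[C@H]2[C@@H]1[C@H](c3cc(OC)c(O)c(OC)c3)[C@H]2c4cc(OC)c(O)c(OC)c4 | intermediate
5 | rac‑[3,4‑bis(4‑hydroxy‑3,5‑dimethoxyphenyl)cyclobutane‑1,2‑diyl]dimethanol, 1,2‑cis, 3,4‑trans | OC[C@H]1[C@@H](CO)[C@H](c2cc(OC)c(O)c(OC)c2)[C@H]1c3cc(OC)c(O)c(OC)c3 | intermediate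
6 | rac‑[3,4‑bis(4‑hydroxy‑3,5‑dimethoxyphenyl)cyclobutane‑1,2‑diyl]bis(methylene) diacetate, 1,2‑cis, 3,4‑trans | CC(=O)OC[C@H]1[C@@H](COC(C)=O)[C@H](c2cc(OC)c(O)c(OC)c2)[C@H]1c3cc(OC)c(O)c(OC)c3 | intermediate
7 | meso‑(2R,3S)‑2,3‑bis[(3,5‑dimethoxy‑4‑oxocyclohexa‑2,5‑dien‑1‑ylidene)methyl]butane‑1,4‑diyl diacetate (bis‑quinone methide) | CC(=O)OC[C@H](C=C1C=C(OC)C(=O)C(OC)=C1)[C@@H](COC(C)=O)C=C2C=C(OC)C(=O)C(OC)=C2 | intermediate (not isolated)
8 | 2‑[hydroxy(4‑hydroxy‑3,5‑dimethoxyphenyl)methyl]‑3‑[(3,5‑dimethoxy‑4‑oxocyclohexa‑2,5‑dien‑1‑ylidene)methyl]butane‑1,4‑diyl diacetate, backbone as in 7, both carbinol epimers, racemic | CC(=O)OC[C@H](C(O)c1cc(OC)c(O)c(OC)c1)[C@@H](COC(C)=O)C=C2C=C(OC)C(=O)C(OC)=C2 | intermediate (not isolated)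
9 | [2,5‑bis(4‑hydroxy‑3,5‑dimethoxyphenyl)oxolane‑3,4‑diyl]bis(methylene) diacetate, 3,4‑cis, mixture of C2/C5 epimers | COc1cc(C2OC(c3cc(OC)c(O)c(OC)c3)[C@H](COC(C)=O)[C@@H]2COC(C)=O)cc(OC)c1O | intermediate (not isolated)
10 | [(2R,3S,4R,5S)‑2,5‑bis(4‑hydroxy‑3,5‑dimethoxyphenyl)oxolane‑3,4‑diyl]bis(methylene) diacetate, meso | COc1cc([C@H]2O[C@@H](c3cc(OC)c(O)c(OC)c3)[C@H](COC(C)=O)[C@@H]2COC(C)=O)cc(OC)c1O | intermediate
11 | [(2R,3S,4R,5S)‑2,5‑bis(4‑hydroxy‑3,5‑dimethoxyphenyl)oxolane‑3,4‑diyl]dimethanol, meso | COc1cc([C@H]2O[C@@H](c3cc(OC)c(O)c(OC)c3)[C@H](CO)[C@@H]2CO)cc(OC)c1O | target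

**Totals**
Total steps: 6. Longest linear sequence: 6 (1 → 2 → 4 → 5 → 6 → 10 → 11).

**Steps most likely to fail**

First risk, step 5 (the new oxygen insertion). The phenoxyl radicals may disproportionate without C–C cleavage, an acetate may take part in the ionisation, or the BF3 stage may drift to an aryl‑tetralin. The fallback uses known chemistry and puts the oxygen between the benzylic carbons before the ring is made. It sets out from 2 and comes back at 9. Acetylation (Ac2O, pyridine) gives the stilbene diacetate F8, and dimethyldioxirane (acetone, 0 °C) gives the trans‑epoxide F9. Photolysis at 254 nm in MeCN (or sensitisation with 1,4‑dicyanonaphthalene) in the presence of maleic anhydride 3 opens the C–C bond of the epoxide to the carbonyl ylide, whose [3+2] cycloaddition gives the cis‑fused oxolane anhydride F10; C3/C4 are cis from the dipolarophile and C2/C5 are mixed. LiAlH4 reduces the anhydride and the aryl acetates to the tetraol epimer mixture F11. Lipase acetylation as in step 4 then gives the epimer mixture 9, which the BF3·OEt2 stage of step 5 converts to 10.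

Second risk, step 2 (photoaddition of a phenolic, very electron‑rich stilbene to maleic anhydride). It may give only E/Z isomerisation, alternating copolymer or phenol acylation. The fallback builds the cyclobutane from two cinnamate units on a template instead. It sets out from 1 and comes back at 7. Knoevenagel–Doebner condensation with malonic acid (pyridine, piperidine, 90 °C) gives sinapic acid F2, and Ac2O/pyridine gives 4‑O‑acetylsinapic acid F3. Coupling with naphthalene‑1,8‑diol (0.5 equiv; EDC·HCl, DMAP, CH2Cl2) gives the naphthalene‑1,8‑diyl bis‑cinnamate F4. The peri template holds the two alkenes parallel, so irradiation at 350 nm (solid state or 5 mM solution) gives the head‑to‑head, cis‑diester photodimer F5 (β‑truxinate type). LiAlH4 releases the cyclobutane diol F6 (1,2‑cis CH2OH, 3,4‑cis aryl), which differs from 5 only at the aryl carbons. Lipase acetylation as in step 4 gives the diacetate F7, which under the step 5 conditions fragments to the same bis‑quinone methide 7.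

Third risk, step 1 (McMurry coupling on an unprotected phenolic aldehyde). Low conversion or pinacol‑stage products are possible. The fallback makes the alkene by metathesis. It sets out from 1 and comes back at 2. Decarboxylative Knoevenagel–Doebner reaction with malonic acid (piperidine, pyridine, 130 °C) gives 2,6‑dimethoxy‑4‑vinylphenol F1, and self‑metathesis with the second‑generation Grubbs catalyst (CH2Cl2, 40 °C, ethene purged) gives 2.

**Further compounds**
F1 | step 1 | 2,6‑dimethoxy‑4‑vinylphenol | COc1cc(C=C)cc(OC)c1O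
F2 | step 2 | sinapic acid, (E)‑3‑(4‑hydroxy‑3,5‑dimethoxyphenyl)prop‑2‑enoic acid | COc1cc(/C=C/C(O)=O)cc(OC)c1O
F3 | step 2 | 4‑O‑acetylsinapic acid, (E)‑3‑(4‑acetoxy‑3,5‑dimethoxyphenyl)prop‑2‑enoic acid | COc1cc(/C=C/C(O)=O)cc(OC)c1OC(C)=O
F4 | step 2 | naphthalene‑1,8‑diyl bis[(E)‑3‑(4‑acetoxy‑3,5‑dimethoxyphenyl)prop‑2‑enoate] | CC(=O)Oc1c(OC)cc(/C=C/C(=O)Oc2cccc3cccc(OC(=O)/C=C/c4cc(OC)c(OC(C)=O)c(OC)c4)c23)cc1OC
F5 | step 2 | naphthalene‑1,8‑diyl 3,4‑bis(4‑acetoxy‑3,5‑dimethoxyphenyl)cyclobutane‑1,2‑dicarboxylate, esters cis, aryls cis, aryl trans to neighbouring ester (meso) | O=C1Oc2cccc3cccc(OC(=O)[C@H]4[C@@H]1[C@H](c5cc(OC)c(OC(C)=O)c(OC)c5)[C@@H]4c6cc(OC)c(OC(C)=O)c(OC)c6)c23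
F6 | step 2 | [3,4‑bis(4‑hydroxy‑3,5‑dimethoxyphenyl)cyclobutane‑1,2‑diyl]dimethanol, 1,2‑cis, 3,4‑cis, 2,3‑trans (meso) | OC[C@H]1[C@@H](CO)[C@H](c2cc(OC)c(O)c(OC)c2)[C@@H]1c3cc(OC)c(O)c(OC)c3
F7 | step 2 | [3,4‑bis(4‑hydroxy‑3,5‑dimethoxyphenyl)cyclobutane‑1,2‑diyl]bis(methylene) diacetate, 1,2‑cis, 3,4‑cis, 2,3‑trans (meso) | CC(=O)OC[C@H]1[C@@H](COC(C)=O)[C@H](c2cc(OC)c(O)c(OC)c2)[C@@H]1c3cc(OC)c(O)c(OC)c3
F8 | step 5 | (E)‑ethene‑1,2‑diylbis(2,6‑dimethoxy‑4,1‑phenylene) diacetate | COc1cc(/C=C/c2cc(OC)c(OC(C)=O)c(OC)c2)cc(OC)c1OC(C)=O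
F9 | step 5 | rac‑trans‑2,3‑bis(4‑acetoxy‑3,5‑dimethoxyphenyl)oxirane | COc1cc([C@H]2O[C@@H]2c3cc(OC)c(OC(C)=O)c(OC)c3)cc(OC)c1OC(C)=O
F10 | step 5 | 4,6‑bis(4‑acetoxy‑3,5‑dimethoxyphenyl)tetrahydro‑1H,3H‑furo[3,4‑c]furan‑1,3‑dione, cis‑fused, C4/C6 epimer mixture | O=C1OC(=O)[C@H]2[C@@H]1C(c3cc(OC)c(OC(C)=O)c(OC)c3)OC2c4cc(OC)c(OC(C)=O)c(OC)c4
F11 | step 5 | [2,5‑bis(4‑hydroxy‑3,5‑dimethoxyphenyl)oxolane‑3,4‑diyl]dimethanol, 3,4‑cis, C2/C5 epimer mixture | COc1cc(C2OC(c3cc(OC)c(O)c(OC)c3)[C@H](CO)[C@@H]2CO)cc(OC)c1O
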